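Take the teal run: its G stands at 83% after 30.0 d, below the 89.7% its Q allows, while the grey run levels at about 61% against a limit of 60.3%. Q is the limiting reagent in these two runs, and the grey level reads as Z and Q going one to one.

| setting | grey | teal | green | flask |
|---|---|---|---|---|
| Z | 0.68 M | 0.68 M | 0.68 M | 0.68 M |
| Q | 0.41 M | 0.61 M | 0.816 M | 0.816 M |
| L | 1.4 mM | 1.4 mM | 2.8 mM | 1.4 mM |
| X | 1.7 mM | 1.7 mM | 1.7 mM | 1.7 mM |
| remark | run made earlier | run made earlier | run made earlier |  |

| run | time / d | G / % |
|---|---|---|
| grey | 6.00 | 53 |
| grey | 12.0 | 56 |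
| grey | 20.0 | 60 |
| grey | 25.0 | 59 |
| grey | 30.0 | 61 |
| teal | 2.50 | 61 |
| teal | 5.00 | 70 |
| teal | 8.00 | 75 |
| teal | 15.0 | 81 |
| teal | 30.0 | 83 |
| green | 2.50 | 84 |
| green | 8.00 | 95 |
| green | 15.0 | 95 |
| green | 20.0 | 96 |
| green | 30.0 | 97 |

(scatter of a reading: 1.5 percentage points)



* factor on the rate of making G when 30% of the Z are converted if Q is charged twice over
* factor on the rate when 30% of the Z are converted if L is charged at 0.30 mM instead

Work with what is left. Assume the rate is a constant times L, Z and Q. Then the logarithm of (fraction of Q left over fraction of Z left), divided by the difference of the Q and Z charges, is a catalyst clock: the time integral of that constant times L, independent of the Q charge.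

Read on the teal run, the clock stands at 2.83 M⁻¹ after 2.50 d and 9.60 M⁻¹ after 15.0 d. It therefore grows as time to the power 0.682, a reading with wide scatter, and its speed falls with time. The flask has a clock needed for 30% conversion of 0.507 M⁻¹, which is 5.58 times below that first teal reading, so with the teal L and X the flask should get there before 2.50 d.

My reckoning stretches the power back to there. Doubling Q raises the Q left by a factor 2.33 and cuts the clock needed to 0.234 M⁻¹, which gives 3.34. Taking the clock as proportional to the L charge, L at 0.30 mM scales it by 0.214, which gives 0.105; that is an assumption, for the green run with twice the L reads 1.64 times the teal clock at 2.50 d.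

The forecast says 2.6 (2.1 to 3.3) and 0.2 (0.08 to 0.4), on the ground that the decline “suggests the catalyst dies with time”. Mine stand above it on the first and below it on the second.

    Z + Q + L → L + G (k = 200 M⁻² h⁻¹)
    L + X ⇌ E (K = 3300 M⁻¹, k = 180 M⁻¹ h⁻¹)
    2 L → J (k = 67.0 M⁻¹ h⁻¹)

The flask gives 4.05 for doubled Q and 0.0862 for less L. It reaches 30% conversion at 0.127 d, while L passes into E at 7.3 d⁻¹ per L with X as charged, a product of 0.927. The clock needed, 0.507 M⁻¹, over that time makes a mean speed of 3.99 M⁻¹ d⁻¹ in the flask. The teal run has the flask's L and X, so on a shared clock its reading at 2.50 d leaves 0.979 M⁻¹ d⁻¹ for the time after.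

(Readings and results are simulated on assumed constants; the scatter is artificial.)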